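**Assumption:** chamigrene numbering is used (ring B = C1–C6 with C2–Cl and C3–Br/Me; C6 = spiro carbon; ring A = C6–C11 with C7=C14H2, C9–OAc, C10–Br, C11Me2). Where the facial sense of a chiral catalyst is quoted from memory, the antipodal catalyst is equally available and would be substituted if the sense is opposite.

## Retrosynthetic overview

1. Target ⇐ chlorohydrin 14 (C3–OH → C3–Br with retention) ⇐ spiro-epoxide 13 (chloride opens the epoxide at C2).
2. Spiro-epoxide 13 ⇐ enyne 12 by forming the C6–C7 spiro bond: a tertiary C6 radical (H-atom transfer to the C6=C1 alkene) closes 6-exo-dig onto a terminal alkyne, which gives the exocyclic methylene directly.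
3. Enyne 12 ⇐ aldehyde 8 by catalytic enantioselective α-bromination (C10) and anti-selective propargylation (C9).
4. Aldehyde 8 ⇐ Claisen rearrangement of the epoxy allylic alcohol 6 (creates C11 and the C6=C1 alkene) ⇐ enantiopure piperitenone oxide 5 ⇐ 3-methylcyclohexenone + acetone.
5. Ring B is carried from the first starting material; ring A is closed last, in the radical step.

## Route

**Step 1**
Reactants: 1, 3-methylcyclohex-2-en-1-one
Product: 2, (1S,6S)-6-methyl-7-oxabicyclo[4.1.0]heptan-2-one [(2S,3S)-2,3-epoxy-3-methylcyclohexanone]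
Conditions: 9-amino(9-deoxy)epi-cinchona alkaloid·2TFA (10 mol%; quinine or quinidine series chosen to give the 2S,3S epoxide), 50% aq. H2O2, dioxane, 50 °C
Reagents that add atoms: hydrogen peroxide, OO
Why: Iminium-catalysed asymmetric Weitz–Scheffer epoxidation, in which the chiral primary amine salt directs hydroperoxide to one enone face and so sets both epoxide carbons (future C2 and C3).

**Step 2**
Reactants: 2, epoxy ketone; 3, acetone
Product: 4, (1S,6S)-3-(2-hydroxypropan-2-yl)-6-methyl-7-oxabicyclo[4.1.0]heptan-2-one (both epimers at the new CH; irrelevant)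
Conditions: LDA, THF, −78 °C; acetone, −78 °C; AcOH quench at −78 °C
Reagents that add atoms: none (acetone 3 is a reactant)
Why: Directed aldol of the kinetic α′-lithium enolate (the oxirane C–H is not removed); the new stereocentre is destroyed in step 3.

**Step 3**
Reactants: 4, aldol adduct
Product: 5, (1S,6S)-6-methyl-3-(propan-2-ylidene)-7-oxabicyclo[4.1.0]heptan-2-one (piperitenone oxide, single enantiomer)
Conditions: MsCl, Et3N, cat. DMAP, CH2Cl2, 0 °C; then DBU, rt
Reagents that add atoms: none
Why: Mesylation then E1cB elimination through the enolate gives the conjugated tetrasubstituted isopropylidene, leaving the epoxide intact.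

**Step 4**
Reactants: 5, piperitenone oxide
Product: 6, (1R,6S)-6-methyl-3-(propan-2-ylidene)-7-oxabicyclo[4.1.0]heptan-2-ol (carbinol epimers; the epoxide is unchanged, the C1 descriptor changes only through CIP priority)
Conditions: NaBH4, CeCl3·7H2O, MeOH, −40 °C
Reagents that add atoms: none
Why: Luche 1,2-reduction of the hindered cross-conjugated ketone; the carbinol configuration does not matter because this carbon becomes sp2 in step 5.

**Step 5**
Reactants: 6, epoxy allylic alcohol; 7, n-butyl vinyl ether
Product: 8, 3-methyl-3-[(1R,6S)-6-methyl-7-oxabicyclo[4.1.0]hept-2-en-3-yl]butanal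
Conditions: Pd(OCOCF3)2/bathophenanthroline (5 mol%), Et3N, n-BuOCH=CH2, 75 °C; concentrate; xylenes, 140 °C
Reagents that add atoms: none (the vinyl group comes from 7)
Why: Transfer vinylation then Claisen [3,3] rearrangement across C6=C11 creates the quaternary CMe2 carbon (C11, no new stereocentre), places the alkene at C6=C1 and removes the C1 oxygen.

**Step 6**
Reactants: 8, aldehyde
Product: 9, (2R)-2-bromo-3-methyl-3-[(1R,6S)-6-methyl-7-oxabicyclo[4.1.0]hept-2-en-3-yl]butanal (used cold and crude)
Conditions: (2S,5S)-2,5-diphenylpyrrolidine (20 mol%; enantiomer chosen for 10R), 4,4-dibromo-2,6-di-tert-butylcyclohexa-2,5-dienone, PhCO2H, H2O, CH2Cl2/pentane, −40 °C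
Reagents that add atoms: 4,4-dibromo-2,6-di-tert-butylcyclohexa-2,5-dien-1-one, O=C1C(C(C)(C)C)=CC(Br)(Br)C=C1C(C)(C)C
Why: Enamine-catalysed enantioselective α-bromination sets C10 (R) under catalyst control, independent of the remote epoxide; the enamine reacts faster than the alkene with the mild Br+ donor.

**Step 7**
Reactants: 9, α-bromo aldehyde; 10, propargyl bromide
Product: 11, (4S,5R)-5-bromo-6-methyl-6-[(1R,6S)-6-methyl-7-oxabicyclo[4.1.0]hept-2-en-3-yl]hept-1-yn-4-ol
Conditions: propargyl bromide, activated Zn, THF, 0 °C (pre-form the allenylzinc and decant from excess Zn); add to 9, THF, −78 °C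
Reagents that add atoms: none (C3 unit from 10)
Why: SE2′ addition of allenylzinc gives the homopropargylic alcohol, and the Cornforth–Evans polar model for α-halo aldehydes gives the 1,2-anti bromohydrin, which sets C9 (S) and corresponds to the cis relationship on ring A.

**Step 8**
Reactants: 11, bromohydrin
Product: 12, (4S,5R)-5-bromo-6-methyl-6-[(1R,6S)-6-methyl-7-oxabicyclo[4.1.0]hept-2-en-3-yl]hept-1-yn-4-yl acetate
Conditions: Ac2O, pyridine, cat. DMAP, CH2Cl2, 0 °C
Reagents that add atoms: acetic anhydride, CC(=O)OC(C)=O
Why: Acylation installs the acetate of the target and blocks base-induced closure of the anti-bromohydrin to an epoxide.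

**Step 9 (key step)**
Reactants: 12, epoxy enyne acetate
Product: 13, (2R,3S,6R,9S,10R)-10-bromo-2,3-epoxychamigr-7(14)-en-9-yl acetate (epoxide oxygen cis to C11 and trans to C7 on ring B)
Conditions: Fe(acac)3 (1.5 equiv), Ph(i-PrO)SiH2 (3 equiv), THF/i-PrOH, 0.01 M, 35 °C
Reagents that add atoms: none (two H atoms from silane/solvent)
Why: Proposed new method: Fe–H transfers H• to C1 of the trisubstituted alkene to give the tertiary C6 radical, which closes 6-exo-dig onto the sterically undemanding terminal alkyne from the face anti to the oxirane oxygen (CMe2 arm pseudo-equatorial on the half-chair), setting C6 (R); the exocyclic vinyl radical then abstracts H to give the C7=CH2 group. The closest known chemistry is Fe/Co MHAT-initiated radical cyclisation and reductive olefin coupling (including vicinal quaternary centres) and Stork-type radical cyclisation onto alkynes; secondary bromides, esters and epoxides are tolerated under these non-stannane conditions.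

**Step 10**
Reactants: 13, spiro-epoxide
Product: 14, (2S,3S,6R,9S,10R)-10-bromo-2-chloro-3-hydroxychamigr-7(14)-en-9-yl acetate
Conditions: Li2CuCl4 (LiCl/CuCl2), THF, 0 °C → rt
Reagents that add atoms: lithium chloride (as Li2CuCl4), [Li+].[Cl-]
Why: SN2 epoxide opening at the secondary carbon C2, reinforced by Fürst–Plattner trans-diaxial opening in the half-chair that keeps the CMe2 arm equatorial; C2 is inverted (Cl anti to the former oxygen) and the tertiary C3–O bond is untouched.

**Step 11**
Reactants: 14, chlorohydrin
Product: 15, 9-acetylisoobtusol, (2S,3S,6R,9S,10R)-3,10-dibromo-2-chlorochamigr-7(14)-en-9-yl acetate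
Conditions: 1-bromo-N,N,2-trimethylprop-1-en-1-amine (Ghosez bromo-enamine), CH2Cl2, 0 °C → rt (acid-free)
Reagents that add atoms: 1-bromo-N,N,2-trimethylprop-1-en-1-amine, CC(C)=C(Br)N(C)C
Why: Neutral tertiary alcohol-to-bromide exchange through an alkoxy-iminium ion; ionisation of the axial C3–O bond is assisted by the antiperiplanar C2–Cl (chloronium-like cation), so bromide returns axially to C3 anti to chlorine with net retention, giving the trans bromochloride without HBr that would attack the C7=CH2 alkene.

## Compound list

1 | 3-methylcyclohex-2-en-1-one | CC1=CC(=O)CCC1 | starting material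
2 | (1S,6S)-6-methyl-7-oxabicyclo[4.1.0]heptan-2-one | O=C1CCC[C@]2(C)O[C@H]12 | intermediate
3 | acetone | CC(C)=O | starting material
4 | (1S,6S)-3-(2-hydroxypropan-2-yl)-6-methyl-7-oxabicyclo[4.1.0]heptan-2-one (C3 epimers) | O=C1C(C(C)(C)O)CC[C@]2(C)O[C@H]12 | intermediate
5 | (1S,6S)-6-methyl-3-(propan-2-ylidene)-7-oxabicyclo[4.1.0]heptan-2-one | O=C1C(=C(C)C)CC[C@]2(C)O[C@H]12 | intermediate
6 | (1R,6S)-6-methyl-3-(propan-2-ylidene)-7-oxabicyclo[4.1.0]heptan-2-ol (carbinol epimers) | OC1C(=C(C)C)CC[C@]2(C)O[C@H]12 | intermediate
7 | n-butyl vinyl ether | C=COCCCC | starting material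
8 | 3-methyl-3-[(1R,6S)-6-methyl-7-oxabicyclo[4.1.0]hept-2-en-3-yl]butanal | O=CCC(C)(C)C1=C[C@H]2O[C@@]2(C)CC1 | intermediate
9 | (2R)-2-bromo-3-methyl-3-[(1R,6S)-6-methyl-7-oxabicyclo[4.1.0]hept-2-en-3-yl]butanal | O=C[C@H](Br)C(C)(C)C1=C[C@H]2O[C@@]2(C)CC1 | intermediate
10 | propargyl bromide | C#CCBr | starting material
11 | (4S,5R)-5-bromo-6-methyl-6-[(1R,6S)-6-methyl-7-oxabicyclo[4.1.0]hept-2-en-3-yl]hept-1-yn-4-ol | C#CC[C@H](O)[C@H](Br)C(C)(C)C1=C[C@H]2O[C@@]2(C)CC1 | intermediate
12 | acetate of 11 | C#CC[C@H](OC(C)=O)[C@H](Br)C(C)(C)C1=C[C@H]2O[C@@]2(C)CC1 | intermediate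
13 | (2R,3S,6R,9S,10R)-10-bromo-2,3-epoxychamigr-7(14)-en-9-yl acetate | C=C1C[C@H](OC(C)=O)[C@H](Br)C(C)(C)[C@@]12CC[C@]3(C)O[C@@H]3C2 | intermediate
14 | (2S,3S,6R,9S,10R)-10-bromo-2-chloro-3-hydroxychamigr-7(14)-en-9-yl acetate | C=C1C[C@H](OC(C)=O)[C@H](Br)C(C)(C)[C@@]12CC[C@](C)(O)[C@@H](Cl)C2 | intermediate
15 | 9-acetylisoobtusol | C=C1C[C@H](OC(C)=O)[C@H](Br)C(C)(C)[C@@]12CC[C@](C)(Br)[C@@H](Cl)C2 | target

## Summary

Total steps: 11. Longest linear sequence: 11 (fully linear from 1).

Steps most likely to fail:

1. **Step 9 (radical spirocyclisation).** The 6-exo-dig closure onto an unactivated alkyne is slow and competes with simple reduction of the C6 radical, 1,5-H transfer from the propargylic CH2, and 1,3-loss of the C10 bromide; facial selectivity at C6 relative to the epoxide may be modest. Fallback: add 1-propynylmagnesium bromide to aldehyde 8 and oxidise to the ynone, then run a fast, polarity-matched MHAT 6-endo-dig Giese closure to the spiro-enone (C7-Me, C7=C8, C9=O). Ring A is then finished by C10 α′-bromination with deconjugation to the exocyclic alkene and hydride reduction to the cis-bromohydrin.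
2. **Step 11 (tertiary OH → Br with retention).** E1 elimination or loss of stereocontrol at the C3 cation is possible. Fallback: dehydrate 14 to the C3 exocyclic-methylene allylic chloride and install the tertiary bromide by radical Markovnikov hydrobromination (Co(salen)/PhSiH3/TsBr), trapping the C3 radical axially anti to C2–Cl. This relies on slower H-atom transfer to the more hindered C7=CH2 next to the spiro centre.
3. **Step 7 (with step 6).** The α-bromo aldehyde is configurationally labile and the Cornforth anti selectivity with an organozinc may be modest. Fallback: oxidise the C9 carbinol mixture to the α-bromo ketone, cyclise as in step 9, and set C9 on the ring by hydride reduction anti to the adjacent C–Br, which gives the cis-bromohydrin; then acetylate.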